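The readings are calculated on assumed constants, and the scatter is random.

At early times intermediate B stood at 29.7% in the south run and 47.3% in the north run, and I began from that difference.

| setting | south | north | flask |
|---|---|---|---|
| starting material | 0.050 M | 0.20 M | 0.10 M |
| reagent | 0.95 equiv | 0.95 equiv | 0.950 equiv |
| remark | run made earlier | run made earlier |  |
| time |  |  | 1.0 h |

| run | time / min | intermediate B / % | target / % |
|---|---|---|---|
| south | 0.667 | 29.7 | 0.1 |
| south | 3.00 | 34.2 | 4.1 |
| south | 12.0 | 7.5 | 16.3 |
| south | 60.0 | 0 | 30.1 |
| north | 0.667 | 47.3 | 0 |
| north | 3.00 | 36.0 | 5.9 |
| north | 12.0 | 5.3 | 16.9 |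
| north | 60.0 | 0 | 29.9 |

(scatter of a reading: 0.5 percentage points)

- the moment within 1.0 h at which there is most intermediate B, in min
- the amount of intermediate B, in percent of the starting material charged, at that time

I took conversion as second-order with near-equal charges: s/(s+1), where s is time over the rise time τr, and τr falls as concentration rises. The first reading of each run gave τr = 0.657 min in the south run, so I reckoned 0.328 min in the flask. The north tail gave a decay time τd = 4.70 min.

I carried ρ, the decay time over the rise time: 14.3 for the flask. In the flask I reckoned decay slower than rise, so I treated it as a correction. Making equals loss where s(s+1) = ρ, so s = 3.32 and I put the flask's peak at 1.09 min. Let φ be the share of converted starting material that reaches intermediate B. I wrote the height as φ times the difference s/(s+1) − (s − ln(s+1))/ρ. The first north reading gave φ = 66.0%, so I reckoned 42.1%.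

The forecast said 1.2 min (0.9 min to 1.7 min) and 40.5% (38% to 43%), adding “The peak is broad”. My time was earlier than the forecast's.

The flask gave 1.23 min and 42.6%, and held 20.3% of intermediate B at 0.100 h.

    starting material + reagent → intermediate A (k = 9.20 /M/min)
    starting material + reagent → intermediate B (k = 20.0 /M/min)
    intermediate B → side product (k = 0.220 /min)
    intermediate A → target (k = 0.0740 /min)

With ρ at 14.3, my reckoning for the flask fell 0.140 min short in time and 0.50 percentage points short in height. I then raised the starting material to 0.25 M in a neighbouring flask, with the same equivalents. There ρ grew to 35.8 and s to 5.50. The same φ gave a height of 49.1%. That neighbouring flask gave 49.4%.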